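## Structural features

The target joins two units through a single C–C bond: a trans-fused eudesmane (rings A and B) and a fully substituted phloroglucinol ring with two formyl groups. The link is the benzylic methine C9′, which also carries an isobutyl group. There are six stereocentres. C5 (α-H), C7 (β-hydroxyisopropyl) and C10 (β-methyl, C14) lie on ring B. C4 (α-hydroxyl, β-methyl syn-axial to C14), C1 (β, equatorial side chain) and C9′ (S) lie on or next to ring A. C10, C1 and C9′ form a contiguous, crowded triad. The C1–C9′ bond, between a neopentyl ring carbon and a doubly ortho-substituted benzylic carbon, is the real difficulty, because C9′ cannot be corrected once it is set. The tertiary carbinols at C4 and C11 ionise or dehydrate under Brønsted and strong Lewis acids, and the trihydroxy-isophthalaldehyde is sensitive to base and oxidants. The arene therefore travels as its trimethyl ether, and formylation and ether cleavage must avoid acid. The key step uses the fact that ring B with C5, C7, C10 and the C11 carbinol is already present in (−)-elemol. Its vinyl group (C1, C2) on C10 and isopropenyl group (C3, C4, C15) on C5 are trans-diequatorial and lack only the C2–C3 bond to become ring A. The C2 oxygen left by that closure then serves the C1–C9′ bond and the C4 carbinol before it is removed.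

## Logic of the disconnections

**23 ⇒ 22 ⇒ 21.** The three aryl O–CH3 bonds and the C11 O–Si bond are cut last. Free phenols next to formyl groups and a free C11 carbinol would not survive the cation, enolate and organolithium steps. The gain is a robust ether, 21. The demand is that both deprotections avoid acid: fluoride at silicon (21 to 22) and thiolate attack at the methyl carbons (22 to 23).

**21 ⇒ 19 ⇒ 18.** The two aryl–CHO bonds at C3′ and C5′ are cut, through the C–Br bonds of 19. Formyl groups would destabilise the benzylic cation needed earlier, so they come after the coupling. The arene of 18 is then a plain trimethoxyphenyl group. Because 18 holds a free tertiary carbinol at C4, formylation must proceed through bromination and halogen–lithium exchange and not through an acidic electrophilic formylation.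

**18 ⇒ 17 ⇒ 15 ⇒ 14.** The C4–O bond and the C2–C3 saturation are traced back to the enone 14. Epoxide 15 places oxygen on C4, the transposition to 17 removes the C2 oxygen in the same operation, and hydrogenation gives 18. This removes a quaternary carbinol stereocentre from the problem. The demand is epoxidation on the α-face, opposite C14.

**14 ⇒ 8 + 12.** The C1–C9′ bond is cut. It is the only bond between terpene and arene and lies α to the C2 carbonyl, so the route becomes convergent. The demand is a nucleophile at the neopentyl C1 (8) and an ionisable benzylic partner (12), with face control at C1 and C9′ and a final epimerisation at C1.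

**12 ⇒ 9 + 10.** The C9′–C10′ bond is cut by a Grignard addition. The racemate is enough, because ionisation flattens C9′ before the coupling.

**8 ⇒ 6 ⇒ 4.** No skeletal bond is cut. 8 comes from 6 by kinetic enolisation at C1, and 6 from 4 by oxidation at C2 and migration of the C4(15) alkene into conjugation. The demand is α′-deprotonation in preference to γ-deprotonation.

**4 ⇒ 3.** The C2–C3 bond is cut, opening ring A. The bicycle is reduced to a monocycle that already holds C5, C7 and C10. The demand is an aldehyde at C2 beside an intact isopropenyl group. The precursor 3 carries the C11 oxygen as a triethylsilyl ether, so that the aluminium Lewis acid meets only the aldehyde and the tertiary carbinol can neither consume it nor ionise.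

**3 ⇒ 2 ⇒ 1.** The C2–O bond and the O–Si bond are cut. The demand is anti-Markovnikov oxidation of the vinyl group of 2 in the presence of the isopropenyl group.

## Other disconnections considered

**Alternative 1:** The cut is at C5–C10 and C6–C7. The forward step is an intramolecular Diels–Alder reaction of the acyclic trienone A1, whose vinyl ketone adds across the (Z)-diene, followed by base epimerisation at C5 to give the trans-fused enone A2.
- In its favour: both rings and two bonds form at once, and C10 and C7 are related through the diene geometry. The C1–C9′ bond and its two stereocentres are made in an open chain before any ring exists. On that point it is better than the chosen plan, where this bond is the weakest link.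
- Against it: a trisubstituted diene terminus with the tether on the inside is a slow class of substrate and is open to 1,5-hydrogen shift. All absolute configuration must be built from scratch. C15 and the C4 hydroxyl still have to be added to the C4 ketone, where a methyl nucleophile would be expected to arrive anti to C14 and give the wrong C4 epimer, so an indirect sequence would be needed. The C8–C9 alkene must also be reduced.
- Comparison: both key steps are pericyclic and well understood, and A2 gains more skeletal bonds in one step. The chosen plan takes C5, C7 and C10 from 1 and should be clearly shorter.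

**Alternative 2:** The cut is first at C6–C7 of a ten-membered ring, then at C1–C9′, C5–C10 and C4–O. A hedycaryol synthase would cyclise the diphosphate A3 to (7R)-hedycaryol A4. The C1=C10 alkene of A4 would then attack the ortho-quinone methide A5, the C10 cation would be captured across the ring by C4=C5, and water would add at C4.
- In its favour: it is the shortest conceivable route. The arene needs no protection, no late formylation and no demethylation. In step count and endgame it is better than the chosen plan.
- Against it: it needs an expressed enzyme and its substrate. A4 rearranges thermally (Cope) to 1 and reacts through several conformers. A5 can also add to alkenes in a hetero-Diels–Alder sense. Five stereocentres (C1, C4, C5, C10, C9′) would be set in one uncatalysed event with no handle for correction.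
- Comparison: the origin of C7 is biological in both plans, so they are equal there. The chosen plan is longer but proceeds through isolable intermediates with a separate control element at each centre.

**Alternative 3:** The cut is at C5–C10 and C8–C9. An exo-selective Diels–Alder reaction of methacrolein A6 with the (E)-diene A7 under a chiral oxazaborolidinium Lewis acid would give the adduct A8, with quaternary C10 and C5 set.
- In its favour: absolute configuration comes from a catalyst, either enantiomer is accessible, and supply does not depend on a natural product. On these points it is better than the chosen plan. The C1 formyl group of A8 is also a good anchor for the C1–C9′ bond.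
- Against it: A8 holds one ring and two stereocentres. Ring A (C1–C2, C2–C3, C3–C4), C1, C9′, C4 and C7 (by face-selective reduction of the C6=C7 alkene) all remain to be made.
- Comparison: the cycloaddition is as reliable as the ene closure. The chosen plan starts with ring B and three stereocentres in place and closes ring A in one step, so it should need far fewer steps.

Key step: step 3

Assumption: (−)-elemol (1), in the configuration drawn, is bought as the isolated natural product. Eudesmane numbering is used, C9′ is the benzylic carbon, and α is the face opposite the C10 methyl (C14).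

## Route

Step 1
Reactants: 1 (−)-elemol
Product: 2 elemol triethylsilyl ether
Conditions: TESOTf, 2,6-lutidine, CH2Cl2, −78 → 0 °C
Reagents that add atoms: triethylsilyl trifluoromethanesulfonate, CC[Si](CC)(CC)OS(=O)(=O)C(F)(F)F
Why: Silyl ether formation at a tertiary alcohol with a silyl triflate and a hindered pyridine base; it masks the C11 carbinol so that the Lewis acid of step 3, the amide base of step 5 and the cation of step 7 meet no free hydroxyl. No stereocentre is touched.

Step 2
Reactants: 2 elemol triethylsilyl ether
Product: 3 11-(triethylsilyloxy)elem-3-en-2-al (vinyl group on C10 turned into CH2CHO)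
Conditions: PdCl2(PhCN)2 (10 mol%), CuCl2·2H2O (10 mol%), AgNO2 (5 mol%), O2 (1 atm), t-BuOH/MeNO2 (15:1), rt
Reagents that add atoms: dioxygen, O=O
Why: Nitrite-modified, aldehyde-selective Wacker oxidation: attack at the internal carbon is disfavoured next to the quaternary C10, so oxygen should go to the terminal carbon, while the 1,1-disubstituted isopropenyl group is a poor Wacker substrate. C10 cannot epimerise, so no stereocentre is at risk.

Step 3
Reactants: 3 11-(triethylsilyloxy)elem-3-en-2-al
Product: 4 11-(triethylsilyloxy)eudesm-4(15)-en-2β-ol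
Conditions: Me2AlCl (2 equiv), CH2Cl2, −78 → −20 °C; aq. potassium sodium tartrate
Reagents that add atoms: none
Why: This is a Lewis-acid-promoted type 2 intramolecular carbonyl-ene reaction, the closest known case being the Me2AlCl cyclisation of 5-methylhex-5-enals to 3-methylenecyclohexanols. Me2AlCl binds the C2 aldehyde, the terminal isopropenyl carbon C3 attacks C2, and a hydrogen of the C15 methyl passes to oxygen through a six-membered array, in concert or through a short-lived tertiary C4 cation, leaving the C4(15) exocyclic alkene. Ring A closes as a six-membered ring, exo with respect to the carbonyl group and endo with respect to the ene double bond, in a chair in which C1 and C4 leave C10 and C5 equatorially, so the trans fusion already present on ring B is retained. The one new stereocentre, C2, is set by the closed transition state, which needs the oxygen axial (β) to reach the C15 hydrogens; this puts it syn to C14, so some 2α-epimer may form, which is harmless because C2 is oxidised in step 4. The selectivity that matters is ene closure over proton-initiated Prins closure, which could capture chloride or remove H5. Me2AlCl should secure it because its methyl groups destroy adventitious acid, the silyl ether keeps the C11 oxygen away from the Lewis acid, and H5 points to the α-face, away from the axial oxygen, so only C15 can donate hydrogen.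

Step 4
Reactants: 4 11-(triethylsilyloxy)eudesm-4(15)-en-2β-ol
Product: 6 11-(triethylsilyloxy)eudesm-3-en-2-one, via β,γ-unsaturated ketone 5 (not isolated)
Conditions: DMP, NaHCO3, CH2Cl2, 0 °C → rt; then DBU, rt
Reagents that add atoms: none
Why: Periodinane oxidation of the secondary alcohol gives 5, whose doubly activated C3 hydrogens let DBU move the alkene into conjugation (base-mediated alkene isomerisation). Both C2 epimers and any alkene isomers of 4 converge here, and the trans fusion at C5 is the thermodynamic one.

Step 5
Reactants: 6 11-(triethylsilyloxy)eudesm-3-en-2-one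
Product: 8 2-(trimethylsilyloxy)-11-(triethylsilyloxy)eudesma-1,3-diene, via lithium dienolate 7 (not isolated)
Conditions: LiN(i-Pr)2, THF, −78 °C; TMSCl, Et3N, −78 → 0 °C
Reagents that add atoms: chlorotrimethylsilane, C[Si](C)(C)Cl
Why: Kinetic deprotonation of a cyclohexenone at the α′ carbon (C1) by a lithium amide at low temperature, as with isophorone, gives the cross-conjugated dienolate 7, which TMSCl traps on oxygen. γ-Deprotonation at C15 or C5 is the thermodynamic path and is avoided by the irreversible conditions.

Step 6
Reactants: 9 2,4,6-trimethoxybenzaldehyde; 10 isobutylmagnesium bromide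
Product: 12 rac-3-methyl-1-(2,4,6-trimethoxyphenyl)butyl acetate, via bromomagnesium alkoxide 11 (not isolated)
Conditions: THF, 0 °C; then Ac2O, DMAP (cat.), 0 °C → rt
Reagents that add atoms: acetic anhydride, CC(=O)OC(C)=O
Why: Grignard addition to the aldehyde, then O-acylation of the magnesium alkoxide in the same flask. The racemate suffices because ionisation in step 7 erases this centre.

Step 7
Reactants: 8 2-(trimethylsilyloxy)-11-(triethylsilyloxy)eudesma-1,3-diene; 12 rac-3-methyl-1-(2,4,6-trimethoxyphenyl)butyl acetate
Product: 14 (9′S)-1β-[3-methyl-1-(2,4,6-trimethoxyphenyl)butyl]-11-(triethylsilyloxy)eudesm-3-en-2-one, via 1α-epimer 13 (not isolated)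
Conditions: TMSOTf (10 mol%), 2,6-di-tert-butyl-4-methylpyridine, CH2Cl2, −78 → −40 °C (slow addition of 12); then NaOMe (0.3 equiv), MeOH, 0 °C → rt
Reagents that add atoms: none
Why: Lewis-acid-mediated SN1 α-alkylation of a silyl enol ether (Mukaiyama-type) by the benzylic cation that three methoxy groups stabilise. The cation should approach C1 anti to C14, with its hydrogen between C2 and C10, the aryl group over the siloxydiene and the isobutyl group outward, which sets 9′S. Methoxide then epimerises C1 through the enolate to the equatorial 1β arrangement, which is also the one produced by protonation anti to C14.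

Step 8
Reactants: 14 (9′S)-1β-[3-methyl-1-(2,4,6-trimethoxyphenyl)butyl]-11-(triethylsilyloxy)eudesm-3-en-2-one
Product: 15 (9′S)-3α,4α-epoxy-1β-[3-methyl-1-(2,4,6-trimethoxyphenyl)butyl]-11-(triethylsilyloxy)eudesman-2-one
Conditions: 30% H2O2, NaOH, MeOH, 0 °C → rt
Reagents that add atoms: hydrogen peroxide, OO
Why: Weitz–Scheffer nucleophilic epoxidation of the enone. Hydroperoxide should add to C4 from the α-face because the β trajectory is 1,3-diaxial to C14, and the enolate then closes the 3α,4α-epoxide, fixing the C4 oxygen α and the C15 methyl β.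

Step 9
Reactants: 15 (9′S)-3α,4α-epoxy-1β-[3-methyl-1-(2,4,6-trimethoxyphenyl)butyl]-11-(triethylsilyloxy)eudesman-2-one
Product: 17 (9′S)-1β-[3-methyl-1-(2,4,6-trimethoxyphenyl)butyl]-11-(triethylsilyloxy)eudesm-2-en-4α-ol, via epoxy hydrazone 16 (not isolated)
Conditions: N2H4·H2O, AcOH, MeOH, 0 °C → rt
Reagents that add atoms: none
Why: Wharton transposition: the hydrazone 16 opens the epoxide and the resulting vinyldiazene loses N2 to leave the C2=C3 alkene. The C4–O bond is never broken, so the 4α-carbinol is retained.

Step 10
Reactants: 17 (9′S)-1β-[3-methyl-1-(2,4,6-trimethoxyphenyl)butyl]-11-(triethylsilyloxy)eudesm-2-en-4α-ol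
Product: 18 (9′S)-1β-[3-methyl-1-(2,4,6-trimethoxyphenyl)butyl]-11-(triethylsilyloxy)eudesman-4α-ol
Conditions: H2 (1 atm), [Ir(cod)(PCy3)(py)]PF6 (5 mol%), CH2Cl2, rt
Reagents that add atoms: none
Why: Hydroxyl-directed homogeneous hydrogenation of the hindered cis-disubstituted alkene by a cationic iridium catalyst. No stereocentre is formed, and this catalyst should neither cleave the allylic tertiary C–O bond nor reduce the arene.

Step 11
Reactants: 18 (9′S)-1β-[3-methyl-1-(2,4,6-trimethoxyphenyl)butyl]-11-(triethylsilyloxy)eudesman-4α-ol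
Product: 19 (9′S)-1β-[1-(3,5-dibromo-2,4,6-trimethoxyphenyl)-3-methylbutyl]-11-(triethylsilyloxy)eudesman-4α-ol
Conditions: NBS (2.1 equiv), MeCN, 0 °C, dark
Reagents that add atoms: N-bromosuccinimide, O=C1CCC(=O)N1Br
Why: Electrophilic aromatic bromination of the only two free ring positions, each activated by two ortho and one para methoxy group. Neutral NBS should leave the tertiary carbinol and the silyl ether untouched.

Step 12
Reactants: 19 (9′S)-1β-[1-(3,5-dibromo-2,4,6-trimethoxyphenyl)-3-methylbutyl]-11-(triethylsilyloxy)eudesman-4α-ol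
Product: 21 (9′S)-1β-[1-(3,5-diformyl-2,4,6-trimethoxyphenyl)-3-methylbutyl]-11-(triethylsilyloxy)eudesman-4α-ol, via dilithio alkoxide 20 (not isolated)
Conditions: t-BuLi (5.5 equiv), THF, −78 °C; DMF, −78 → 0 °C; H2O
Reagents that add atoms: N,N-dimethylformamide, CN(C)C=O
Why: The first equivalent of t-BuLi forms the C4 alkoxide and four more effect double bromine–lithium exchange to 20, each carbanion flanked by two methoxy groups; DMF then formylates both positions (Bouveault-type). The tetrahedral adducts persist until work-up, so over-addition is excluded and no acid touches the carbinols.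

Step 13
Reactants: 21 (9′S)-1β-[1-(3,5-diformyl-2,4,6-trimethoxyphenyl)-3-methylbutyl]-11-(triethylsilyloxy)eudesman-4α-ol
Product: 22 tri-O-methyl ether of the target
Conditions: HF·pyridine, pyridine, THF, 0 °C → rt
Reagents that add atoms: none
Why: Fluoride-mediated cleavage of the tertiary silyl ether under buffered conditions that should spare the aldehydes and both tertiary carbinols.

Step 14
Reactants: 22 tri-O-methyl ether of the target
Product: 23 target
Conditions: 4-MeC6H4SNa (10 equiv), DMPU, 120 °C; then 1 M HCl (work-up)
Reagents that add atoms: none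
Why: Nucleophilic (SN2) demethylation of aryl methyl ethers by an arenethiolate in a dipolar aprotic solvent: each phenoxide leaving group is stabilised by ortho and para formyl groups. The basic medium spares the C4 and C11 carbinols, which acidic ether cleavage would ionise, and acidification on work-up frees the triphenol.

## Compound list

1 | (−)-elemol | C=C(C)[C@@H]1C[C@H](C(C)(C)O)CC[C@]1(C=C)C | starting material
2 | elemol triethylsilyl ether | C=C(C)[C@@H]1C[C@H](C(C)(C)O[Si](CC)(CC)CC)CC[C@]1(C=C)C | intermediate
3 | 11-(triethylsilyloxy)elem-3-en-2-al | C=C(C)[C@@H]1C[C@H](C(C)(C)O[Si](CC)(CC)CC)CC[C@]1(CC=O)C | intermediate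
4 | 11-(triethylsilyloxy)eudesm-4(15)-en-2β-ol (5α-H, 7β, 10β-Me) | C1[C@H](O)CC(=C)[C@@H]2C[C@H](C(C)(C)O[Si](CC)(CC)CC)CC[C@]21C | intermediate
5 | 11-(triethylsilyloxy)eudesm-4(15)-en-2-one | O=C1CC(=C)[C@@H]2C[C@H](C(C)(C)O[Si](CC)(CC)CC)CC[C@@]2(C)C1 | intermediate (not isolated)
6 | 11-(triethylsilyloxy)eudesm-3-en-2-one | O=C1C=C(C)[C@@H]2C[C@H](C(C)(C)O[Si](CC)(CC)CC)CC[C@@]2(C)C1 | intermediate
7 | lithium 11-(triethylsilyloxy)eudesma-1,3-dien-2-olate | [Li]OC1=C[C@]2(C)CC[C@@H](C(C)(C)O[Si](CC)(CC)CC)C[C@H]2C(C)=C1 | intermediate (not isolated)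
8 | 2-(trimethylsilyloxy)-11-(triethylsilyloxy)eudesma-1,3-diene | C[Si](C)(C)OC1=C[C@]2(C)CC[C@@H](C(C)(C)O[Si](CC)(CC)CC)C[C@H]2C(C)=C1 | intermediate
9 | 2,4,6-trimethoxybenzaldehyde | COc1cc(OC)c(C=O)c(OC)c1 | starting material
10 | isobutylmagnesium bromide | CC(C)C[Mg]Br | starting material
11 | bromomagnesium 3-methyl-1-(2,4,6-trimethoxyphenyl)butan-1-olate | CC(C)CC(O[Mg]Br)c1c(OC)cc(OC)cc1OC | intermediate (not isolated)
12 | rac-3-methyl-1-(2,4,6-trimethoxyphenyl)butyl acetate | CC(C)CC(OC(C)=O)c1c(OC)cc(OC)cc1OC | intermediate
13 | (9′S)-1α-[3-methyl-1-(2,4,6-trimethoxyphenyl)butyl]-11-(triethylsilyloxy)eudesm-3-en-2-one | CC(C)C[C@H](c1c(OC)cc(OC)cc1OC)[C@H]1C(=O)C=C(C)[C@@H]2C[C@H](C(C)(C)O[Si](CC)(CC)CC)CC[C@]21C | intermediate (not isolated)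
14 | (9′S)-1β-[3-methyl-1-(2,4,6-trimethoxyphenyl)butyl]-11-(triethylsilyloxy)eudesm-3-en-2-one | CC(C)C[C@H](c1c(OC)cc(OC)cc1OC)[C@@H]1C(=O)C=C(C)[C@@H]2C[C@H](C(C)(C)O[Si](CC)(CC)CC)CC[C@]21C | intermediate
15 | (9′S)-3α,4α-epoxy-1β-[3-methyl-1-(2,4,6-trimethoxyphenyl)butyl]-11-(triethylsilyloxy)eudesman-2-one | CC(C)C[C@H](c1c(OC)cc(OC)cc1OC)[C@@H]1C(=O)[C@H]3O[C@@]3(C)[C@@H]2C[C@H](C(C)(C)O[Si](CC)(CC)CC)CC[C@]21C | intermediate
16 | hydrazone of 15 at C2 | CC(C)C[C@H](c1c(OC)cc(OC)cc1OC)[C@@H]1C(=NN)[C@H]3O[C@@]3(C)[C@@H]2C[C@H](C(C)(C)O[Si](CC)(CC)CC)CC[C@]21C | intermediate (not isolated)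
17 | (9′S)-1β-[3-methyl-1-(2,4,6-trimethoxyphenyl)butyl]-11-(triethylsilyloxy)eudesm-2-en-4α-ol | CC(C)C[C@H](c1c(OC)cc(OC)cc1OC)[C@@H]1C=C[C@@](C)(O)[C@@H]2C[C@H](C(C)(C)O[Si](CC)(CC)CC)CC[C@]21C | intermediate
18 | (9′S)-1β-[3-methyl-1-(2,4,6-trimethoxyphenyl)butyl]-11-(triethylsilyloxy)eudesman-4α-ol | CC(C)C[C@H](c1c(OC)cc(OC)cc1OC)[C@@H]1CC[C@@](C)(O)[C@@H]2C[C@H](C(C)(C)O[Si](CC)(CC)CC)CC[C@]21C | intermediate
19 | (9′S)-1β-[1-(3,5-dibromo-2,4,6-trimethoxyphenyl)-3-methylbutyl]-11-(triethylsilyloxy)eudesman-4α-ol | CC(C)C[C@H](c1c(OC)c(Br)c(OC)c(Br)c1OC)[C@@H]1CC[C@@](C)(O)[C@@H]2C[C@H](C(C)(C)O[Si](CC)(CC)CC)CC[C@]21C | intermediate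
20 | 3′,5′-dilithio lithium 4-alkoxide derived from 19 | CC(C)C[C@H](c1c(OC)c([Li])c(OC)c([Li])c1OC)[C@@H]1CC[C@@](C)(O[Li])[C@@H]2C[C@H](C(C)(C)O[Si](CC)(CC)CC)CC[C@]21C | intermediate (not isolated)
21 | (9′S)-1β-[1-(3,5-diformyl-2,4,6-trimethoxyphenyl)-3-methylbutyl]-11-(triethylsilyloxy)eudesman-4α-ol | CC(C)C[C@H](c1c(OC)c(C=O)c(OC)c(C=O)c1OC)[C@@H]1CC[C@@](C)(O)[C@@H]2C[C@H](C(C)(C)O[Si](CC)(CC)CC)CC[C@]21C | intermediate
22 | (9′S)-1β-[1-(3,5-diformyl-2,4,6-trimethoxyphenyl)-3-methylbutyl]eudesmane-4α,11-diol | CC(C)C[C@H](c1c(OC)c(C=O)c(OC)c(C=O)c1OC)[C@@H]1CC[C@@](C)(O)[C@@H]2C[C@H](C(C)(C)O)CC[C@]21C | intermediate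
23 | target | CC(C)C[C@H](c1c(O)c(C=O)c(O)c(C=O)c1O)[C@@H]1CC[C@@](C)(O)[C@@H]2C[C@H](C(C)(C)O)CC[C@]21C | target

## Step count and least certain steps

Total: 14 steps. Longest linear sequence: 13 steps (steps 1–5 and 7–14, from 1 to 23). Step 6 makes 12 in one operation from 9 and 10.

**Step 3 (key step).**
- What may go wrong: proton-initiated Prins closure may compete with the concerted ene process, leading to chloride capture at C4 or loss of H5 and with it the trans fusion. Closure may also be slow, because the aluminium-bound oxygen must pass syn-axial to C14, which leaves time for aldehyde self-condensation.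
- Fallback, from 3 back to 4: ene-type allylic chlorination of the isopropenyl group (NCS, PhSeCl cat., CH2Cl2) should give the allylic chloride aldehyde F1. An intramolecular Barbier allylation (Zn dust, THF/aq. NH4Cl, rt) would then form the same C2–C3 bond through the γ-carbon of the allylzinc and restore the exocyclic C4(15) alkene, arriving at 4. Either C2 epimer is usable.

**Step 7.**
- What may go wrong: poor topicity at C9′ (attack on both faces of the planar cation), loss of the cation by elimination or by Friedel–Crafts self-condensation, and a slow or unfavourable equilibrium at C1.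
- Fallback, from 8, 9 and 10 back to 14:
  - Grignard addition of 10 to 9 with aqueous work-up gives the racemic carbinol F4, and separation on a chiral stationary phase gives the (R)-carbinol F5.
  - Complexation with Cr(CO)3(MeCN)3 gives the tricarbonylchromium carbinol complex F6, and acetylation gives the complexed acetate F7.
  - Ionisation of F7 (BF3·OEt2, CH2Cl2, −78 °C) in the presence of 8 should proceed with loss of acetate anti to chromium and capture of the configurationally stable cation on the same exo face. This is overall retention, so the reagent fixes 9′S in the complexed ketone F8.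
  - Oxidative decomplexation (I2, THF) and NaOMe/MeOH then lead back to 14.

**Step 14.**
- What may go wrong: cleavage of the last ether may stall once two phenoxides are present, the thiolate may add to the formyl groups or substitute on the electron-poor ring, and the product may degrade at the temperature needed.
- Fallback, from 8 to 23, replacing methyl by benzyl ethers that are removed by neutral hydrogenolysis:
  - 2,4,6-Tris(benzyloxy)benzaldehyde F10 is treated as in step 6 to give the tribenzyl acetate F11.
  - Coupling with 8 as in step 7 gives the enone F12.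
  - The conditions of steps 8–10 then give the epoxy ketone F13, the allylic alcohol F14 and the saturated carbinol F15. The iridium catalyst of step 10 leaves benzyl ethers intact.
  - Steps 11–13 give the dibromide F16, the silylated dialdehyde F17 and the dialdehyde diol F18.
  - H2 with Pd/C (palladium on carbon) in EtOAc then removes the three benzyl groups to give 23.

**Step 2.**
- What may go wrong: competing oxidation at the internal carbon, palladium-promoted allylic isomerisation of the isopropenyl group, or acid-mediated cyclisation of the aldehyde as it forms.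
- Fallback, from 2 back to 3: rhodium-catalysed hydroboration (pinacolborane, RhCl(PPh3)3, THF), which favours the monosubstituted alkene, gives the pinacol boronate F2. Oxidation (NaBO3·4H2O, THF/H2O) gives the primary alcohol F3, and periodinane oxidation gives 3.

**Step 12.**
- What may go wrong: incomplete second halogen–lithium exchange, or proton quench of one carbanion, giving mono-formylation.
- Fallback, from 19 back to 21: double Suzuki–Miyaura vinylation (potassium vinyltrifluoroborate, Pd(OAc)2, SPhos, K3PO4, THF/H2O, 80 °C) gives the divinyl arene F9. Lemieux–Johnson cleavage (OsO4 cat., NaIO4, 2,6-lutidine, dioxane/H2O) then gives 21.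

## Further compounds

F1 | step 3 | 15-chloro-11-(triethylsilyloxy)elem-3-en-2-al (isopropenyl turned into 2-(chloromethyl)vinyl) | C=C(CCl)[C@@H]1C[C@H](C(C)(C)O[Si](CC)(CC)CC)CC[C@]1(CC=O)C
F2 | step 2 | pinacol boronate of 2 at C2 (C10 bears CH2CH2Bpin) | C=C(C)[C@@H]1C[C@H](C(C)(C)O[Si](CC)(CC)CC)CC[C@]1(CCB2OC(C)(C)C(C)(C)O2)C
F3 | step 2 | 11-(triethylsilyloxy)elem-3-en-2-ol | C=C(C)[C@@H]1C[C@H](C(C)(C)O[Si](CC)(CC)CC)CC[C@]1(CCO)C
F4 | step 7 | rac-3-methyl-1-(2,4,6-trimethoxyphenyl)butan-1-ol | CC(C)CC(O)c1c(OC)cc(OC)cc1OC
F5 | step 7 | (R)-3-methyl-1-(2,4,6-trimethoxyphenyl)butan-1-ol | CC(C)C[C@@H](O)c1c(OC)cc(OC)cc1OC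
F6 | step 7 | tricarbonylchromium η6-arene complex of F5 | CC(C)C[C@@H](O)c1c(OC)cc(OC)cc1OC.[Cr].[C-]#[O+].[C-]#[O+].[C-]#[O+]
F7 | step 7 | tricarbonylchromium η6-arene complex of the (R)-acetate | CC(C)C[C@@H](OC(C)=O)c1c(OC)cc(OC)cc1OC.[Cr].[C-]#[O+].[C-]#[O+].[C-]#[O+]
F8 | step 7 | tricarbonylchromium η6-arene complex of the (9′S)-ketone 13 | CC(C)C[C@H](c1c(OC)cc(OC)cc1OC)[C@H]1C(=O)C=C(C)[C@@H]2C[C@H](C(C)(C)O[Si](CC)(CC)CC)CC[C@]21C.[Cr].[C-]#[O+].[C-]#[O+].[C-]#[O+]
F9 | step 12 | (9′S)-1β-[1-(2,4,6-trimethoxy-3,5-divinylphenyl)-3-methylbutyl]-11-(triethylsilyloxy)eudesman-4α-ol | CC(C)C[C@H](c1c(OC)c(C=C)c(OC)c(C=C)c1OC)[C@@H]1CC[C@@](C)(O)[C@@H]2C[C@H](C(C)(C)O[Si](CC)(CC)CC)CC[C@]21C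
F10 | step 14 | 2,4,6-tris(benzyloxy)benzaldehyde | O=Cc1c(OCc2ccccc2)cc(OCc2ccccc2)cc1OCc1ccccc1
F11 | step 14 | rac-1-[2,4,6-tris(benzyloxy)phenyl]-3-methylbutyl acetate | CC(C)CC(OC(C)=O)c1c(OCc4ccccc4)cc(OCc4ccccc4)cc1OCc4ccccc4
F12 | step 14 | tribenzyl analogue of 14 | CC(C)C[C@H](c1c(OCc4ccccc4)cc(OCc4ccccc4)cc1OCc4ccccc4)[C@@H]1C(=O)C=C(C)[C@@H]2C[C@H](C(C)(C)O[Si](CC)(CC)CC)CC[C@]21C
F13 | step 14 | tribenzyl analogue of 15 | CC(C)C[C@H](c1c(OCc4ccccc4)cc(OCc4ccccc4)cc1OCc4ccccc4)[C@@H]1C(=O)[C@H]3O[C@@]3(C)[C@@H]2C[C@H](C(C)(C)O[Si](CC)(CC)CC)CC[C@]21C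
F14 | step 14 | tribenzyl analogue of 17 | CC(C)C[C@H](c1c(OCc4ccccc4)cc(OCc4ccccc4)cc1OCc4ccccc4)[C@@H]1C=C[C@@](C)(O)[C@@H]2C[C@H](C(C)(C)O[Si](CC)(CC)CC)CC[C@]21C
F15 | step 14 | tribenzyl analogue of 18 | CC(C)C[C@H](c1c(OCc4ccccc4)cc(OCc4ccccc4)cc1OCc4ccccc4)[C@@H]1CC[C@@](C)(O)[C@@H]2C[C@H](C(C)(C)O[Si](CC)(CC)CC)CC[C@]21C
F16 | step 14 | tribenzyl analogue of 19 | CC(C)C[C@H](c1c(OCc4ccccc4)c(Br)c(OCc4ccccc4)c(Br)c1OCc4ccccc4)[C@@H]1CC[C@@](C)(O)[C@@H]2C[C@H](C(C)(C)O[Si](CC)(CC)CC)CC[C@]21C
F17 | step 14 | tribenzyl analogue of 21 | CC(C)C[C@H](c1c(OCc4ccccc4)c(C=O)c(OCc4ccccc4)c(C=O)c1OCc4ccccc4)[C@@H]1CC[C@@](C)(O)[C@@H]2C[C@H](C(C)(C)O[Si](CC)(CC)CC)CC[C@]21C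
F18 | step 14 | tri-O-benzyl ether of the target | CC(C)C[C@H](c1c(OCc4ccccc4)c(C=O)c(OCc4ccccc4)c(C=O)c1OCc4ccccc4)[C@@H]1CC[C@@](C)(O)[C@@H]2C[C@H](C(C)(C)O)CC[C@]21C
A1 | alternative 1 | acyclic (Z,E)-trienone carrying the C1 side chain and silylated C11 carbinol | C=CC(=O)CC[C@@H]([C@H](CC(C)C)c1c(OC)cc(OC)cc1OC)/C(C)=C\C=C\C(C)(C)O[Si](CC)(CC)CC
A2 | alternative 1 | trans-fused 15-nor-eudesm-8-en-4-one with the C1 side chain and silylated C11 carbinol | CC(C)C[C@H](c1c(OC)cc(OC)cc1OC)[C@@H]2CCC(=O)[C@@H]3C[C@H](C(C)(C)O[Si](CC)(CC)CC)C=C[C@]32C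
A3 | alternative 2 | (2E,6E)-farnesyl diphosphate | CC(C)=CCC/C(C)=C/CC/C(C)=C/COP(=O)(O)OP(=O)(O)O
A4 | alternative 2 | (7R)-hedycaryol | C1/C=C(C)/CC[C@@H](C(C)(C)O)C/C=C(C)/C1
A5 | alternative 2 | ortho-quinone methide of 3,5-diformyl-2,4,6-trihydroxy-(3-methylbutyl)benzene | CC(C)CC=C1C(=O)C(C=O)=C(O)C(C=O)=C1O
A6 | alternative 3 | methacrolein | C=C(C)C=O
A7 | alternative 3 | (E)-diene with C7 silyloxyisopropyl and C5 ketal branch | C=C(C(C)(C)O[Si](C)(C)C(C)(C)C)/C=C/C1(C)OCCO1
A8 | alternative 3 | exo cycloadduct (ring B with C10 formyl and methyl, C5 ketal branch) | O=C[C@]1(C)CCC(C(C)(C)O[Si](C)(C)C(C)(C)C)=C[C@H]1C2(C)OCCO2
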